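**Retrosynthetic overview**

- The last step is a single BBr3 treatment that strips nineteen methyl and two ethyl groups from a fully alkylated octamer in which all seven diaryl ether links are already in place.
- The ethers B–O–C, D–O–E and F–O–G are each cut between a 2,6-dialkoxyphenol oxygen (C4–O of ring B, D or F) and C1 of a brominated ring (Ullmann coupling). The ethers C–O–D, E–O–F and G–O–H are cut between the C2 hydroxyl of one bromophenol and an arylboronic acid (Chan–Lam coupling), so one CD (= EF) bromide and one GH bromide serve as building blocks.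
- The strategy rests on ring B: it bears oxygen at C1 (ether to ring A), C3, C4 (ether to ring C) and C5, with the C1 and C3 oxygens meta to each other. A vinylketene from a 3,4-dialkoxycyclobutenone and an aryloxyacetylene give exactly this pattern, so ring B is built de novo with the hindered ring A oxygen (between two methoxy groups) already attached as an ynol ether.
- Ring order: A is bought, B is made by benzannulation, then C+D, E+F and G+H are added pairwise.

Key step: step 4

Remark: the cyclobutenone carries ethoxy instead of methoxy at C3 (a spectator that falls in the last step) because it is then available in one step from purchasable ethoxyacetylene, and the new ring B hydroxyl is ethylated too, so ring B is symmetric. The target is achiral, so no stereocentre has to be set. 2,4,6-Trimethoxyphenol, 2-(benzyloxy)acetyl chloride, 5-bromo-1,2,3-trimethoxybenzene, 4-bromo-2,6-dimethoxyphenol and (3,4,5-trimethoxyphenyl)boronic acid are taken as purchasable.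

**Route**

Step 1
Reactants: 1 2-(benzyloxy)acetyl chloride; 2 ethoxyacetylene
Product: 4 4-(benzyloxy)-3-ethoxycyclobut-2-en-1-one (racemic), via benzyloxyketene 3 (not isolated)
Conditions: Et3N, Et2O, 0 °C → rt (1 added slowly to excess 2)
Reagents that add atoms: none
Why: Et3N converts the acid chloride into benzyloxyketene 3, which is trapped in a ketene–ynol ether [2+2] cycloaddition in which the nucleophilic CH carbon of the alkyne bonds to the ketene carbonyl carbon, giving the 3-alkoxycyclobutenone directly; the C4 stereocentre forms racemic and is erased in step 4.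

Step 2
Reactants: 5 2,4,6-trimethoxyphenol; 6 trichloroethylene
Product: 8 2-{[(E)-1,2-dichloroethenyl]oxy}-1,3,5-trimethoxybenzene, via dichloroacetylene 7 (not isolated)
Conditions: K2CO3, DMF, 70 °C, Ar
Reagents that add atoms: none
Why: The phenoxide adds to dichloroacetylene 7 formed in situ from trichloroethylene by base (elimination–addition, anti addition giving the E-dichlorovinyl ether), the standard first stage of aryl ynol ether synthesis.

Step 3
Reactants: 8 2-{[(E)-1,2-dichloroethenyl]oxy}-1,3,5-trimethoxybenzene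
Product: 11 2-(ethynyloxy)-1,3,5-trimethoxybenzene, via chloroethynyl ether 9 (not isolated), via lithium acetylide 10 (not isolated)
Conditions: n-BuLi (2.5 equiv), Et2O, −78 → −40 °C; then MeOH, −78 °C
Reagents that add atoms: none
Why: n-BuLi eliminates HCl to chloroalkyne 9 and then exchanges chlorine for lithium to give acetylide 10, which methanol protonates at low temperature to the terminal ynol ether (dichlorovinyl ether to alkynyl ether conversion).

Step 4
Reactants: 4 4-(benzyloxy)-3-ethoxycyclobut-2-en-1-one; 11 2-(ethynyloxy)-1,3,5-trimethoxybenzene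
Product: 16 2-(benzyloxy)-3-ethoxy-5-(2,4,6-trimethoxyphenoxy)phenol (rings A and B), via vinylketene 12 (not isolated), via vinylcyclobutenone 13 (not isolated), via dienylketene 14 (not isolated), via cyclohexadienone 15 (not isolated)
Conditions: PhMe, 80 → 110 °C, Ar (11 in excess, 4 added slowly)
Reagents that add atoms: none
Why: Danheiser benzannulation: thermal conrotatory 4π-electrocyclic opening of 4 gives vinylketene 12, whose ketene C=C bond undergoes [2+2] cycloaddition with ynol ether 11 to give 4-vinylcyclobutenone 13, and reversible 4π opening of 13 to dienylketene 14, 6π-electrocyclisation to cyclohexadienone 15 and enolisation should deliver phenol 16. The closest known reaction type is the benzannulation of cyclobutenones with alkoxy- and siloxyacetylenes, and an aryloxyacetylene is an ynol ether of the same polarisation. Ring B is the only ring closed, by the 6π-electrocyclisation that joins the former ketene carbon to the benzyloxy-bearing carbon (ring B C3–C4) after the [2+2] step has made C2–C3 and C1–C6. No stereocentre is set, because the racemic centres of 4, 13 and 15 all become sp2 carbons of the arene. The step needs regioselectivity in the [2+2] event, which the ynol ether secures because its unsubstituted nucleophilic carbon attacks the electrophilic ketene carbon and so places the aryloxy group meta to the new hydroxyl and para to the benzyloxy group. It also needs the alkyne to trap 12 faster than 12 dimerises, which is served by an excess of 11 and slow addition of 4.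

Step 5
Reactants: 16 2-(benzyloxy)-3-ethoxy-5-(2,4,6-trimethoxyphenoxy)phenol
Product: 17 2-(benzyloxy)-1,3-diethoxy-5-(2,4,6-trimethoxyphenoxy)benzene
Conditions: EtI, K2CO3, DMF, 50 °C
Reagents that add atoms: iodoethane, CCI
Why: Williamson O-ethylation of the single free phenol makes the two flanking ring B ethers identical while the central oxygen stays benzyl-protected.

Step 6
Reactants: 17 2-(benzyloxy)-1,3-diethoxy-5-(2,4,6-trimethoxyphenoxy)benzene
Product: 18 2,6-diethoxy-4-(2,4,6-trimethoxyphenoxy)phenol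
Conditions: H2 (1 atm), 10% Pd/C, EtOAc/EtOH, rt
Reagents that add atoms: none
Why: Catalytic hydrogenolysis cleaves only the benzyl ether and frees the ring B C4 hydroxyl; methyl, ethyl and diaryl ethers are inert.

Step 7
Reactants: 19 5-bromo-1,2,3-trimethoxybenzene
Product: 21 6-bromo-2,3,4-trimethoxybenzaldehyde, via chloro ether 20 (not isolated)
Conditions: Cl2CHOMe, TiCl4, CH2Cl2, −78 → 0 °C; then H2O
Reagents that add atoms: dichloromethyl methyl ether, COC(Cl)Cl; water, O
Why: Rieche formylation of an activated arene whose two free positions are equivalent (each ortho and para to a methoxy group), so only one aldehyde can form; chloro ether 20 is hydrolysed on work-up.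

Step 8
Reactants: 21 6-bromo-2,3,4-trimethoxybenzaldehyde
Product: 23 6-bromo-2,3,4-trimethoxyphenol, via aryl formate 22 (not isolated)
Conditions: mCPBA, CH2Cl2, 0 °C → rt; then HCl (cat.), MeOH, rt
Reagents that add atoms: 3-chloroperbenzoic acid, OOC(=O)c1cccc(Cl)c1
Why: Dakin-type Baeyer–Villiger oxidation in which the electron-rich aryl group migrates to give formate 22, whose acid-catalysed methanolysis leaves a hydroxyl ortho to bromine with no regiochemical ambiguity.

Step 9
Reactants: 24 4-bromo-2,6-dimethoxyphenol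
Product: 25 2-(benzyloxy)-5-bromo-1,3-dimethoxybenzene
Conditions: BnBr, K2CO3, DMF, rt
Reagents that add atoms: benzyl bromide, BrCc1ccccc1
Why: Williamson benzylation protects the hydroxyl that later becomes the nucleophilic oxygen of rings D and F.

Step 10
Reactants: 25 2-(benzyloxy)-5-bromo-1,3-dimethoxybenzene
Product: 28 [4-(benzyloxy)-3,5-dimethoxyphenyl]boronic acid, via aryllithium 26 (not isolated), via lithium borate 27 (not isolated)
Conditions: n-BuLi, THF, −78 °C; B(OiPr)3, −78 °C → rt; 1 M HCl
Reagents that add atoms: triisopropyl borate, CC(C)OB(OC(C)C)OC(C)C; water, O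
Why: Bromine–lithium exchange at low temperature, borylation of aryllithium 26 and acidic hydrolysis of ate complex 27 is the standard arylboronic acid synthesis and leaves the benzyl ether untouched.

Step 11
Reactants: 23 6-bromo-2,3,4-trimethoxyphenol; 28 [4-(benzyloxy)-3,5-dimethoxyphenyl]boronic acid
Product: 29 2-(benzyloxy)-5-(6-bromo-2,3,4-trimethoxyphenoxy)-1,3-dimethoxybenzene (CD and EF building block)
Conditions: Cu(OAc)2 (0.5 equiv), pyridine, 4 Å MS, CH2Cl2, O2 (1 atm), rt
Reagents that add atoms: none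
Why: Chan–Lam oxidative O-arylation runs at room temperature, accepts di-ortho-substituted ortho-halophenols and does not touch the C–Br bond needed in steps 13 and 15.

Step 12
Reactants: 23 6-bromo-2,3,4-trimethoxyphenol; 30 (3,4,5-trimethoxyphenyl)boronic acid
Product: 31 1-bromo-3,4,5-trimethoxy-2-(3,4,5-trimethoxyphenoxy)benzene (GH building block)
Conditions: Cu(OAc)2 (0.5 equiv), pyridine, 4 Å MS, CH2Cl2, O2 (1 atm), rt
Reagents that add atoms: none
Why: The same Chan–Lam O-arylation as in step 11, here with the purchasable ring H boronic acid.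

Step 13
Reactants: 18 2,6-diethoxy-4-(2,4,6-trimethoxyphenoxy)phenol; 29 2-(benzyloxy)-5-(6-bromo-2,3,4-trimethoxyphenoxy)-1,3-dimethoxybenzene
Product: 32 tetramer benzyl ether (rings A to D)
Conditions: CuI (20 mol %), picolinic acid (40 mol %), K3PO4, DMSO, 100 °C, Ar
Reagents that add atoms: none
Why: Ullmann diaryl ether coupling under the CuI–picolinic acid system, which is suited to hindered 2,6-disubstituted phenols and ortho-substituted aryl bromides, joins the ring B C4 oxygen to ring C C1.

Step 14
Reactants: 32 tetramer benzyl ether (rings A to D)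
Product: 33 tetramer phenol (rings A to D; free hydroxyl at ring D C4)
Conditions: H2 (1 atm), 10% Pd/C, EtOAc/MeOH, rt
Reagents that add atoms: none
Why: Hydrogenolysis of the single benzyl ether frees the ring D C4 hydroxyl, again a 2,6-dimethoxyphenol ready for the next coupling.

Step 15
Reactants: 33 tetramer phenol (rings A to D); 29 2-(benzyloxy)-5-(6-bromo-2,3,4-trimethoxyphenoxy)-1,3-dimethoxybenzene
Product: 34 hexamer benzyl ether (rings A to F)
Conditions: CuI (20 mol %), picolinic acid (40 mol %), K3PO4, DMSO, 100 °C, Ar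
Reagents that add atoms: none
Why: Second use of the same Ullmann coupling, since the ring D phenol of 33 is of the same steric and electronic type as 18 and the bromide is the same.

Step 16
Reactants: 34 hexamer benzyl ether (rings A to F)
Product: 35 hexamer phenol (rings A to F; free hydroxyl at ring F C4)
Conditions: H2 (1 atm), 10% Pd/C, EtOAc/MeOH, rt
Reagents that add atoms: none
Why: Hydrogenolysis frees the ring F C4 hydroxyl without touching any other ether.

Step 17
Reactants: 35 hexamer phenol (rings A to F); 31 1-bromo-3,4,5-trimethoxy-2-(3,4,5-trimethoxyphenoxy)benzene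
Product: 36 fully alkylated octamer (rings A to H; nineteen OMe and two OEt)
Conditions: CuI (20 mol %), picolinic acid (40 mol %), K3PO4, DMSO, 100 °C, Ar
Reagents that add atoms: none
Why: Third Ullmann coupling of the same type completes the heptaether skeleton.

Step 18
Reactants: 36 fully alkylated octamer
Product: 37 target CNP0206369.0
Conditions: BBr3 (excess), CH2Cl2, −78 °C → rt; then MeOH/H2O, 0 °C, Ar; degassed solvents for purification
Reagents that add atoms: none
Why: BBr3 ether cleavage, in which bromide attacks the alkyl carbon of each boron-complexed alkyl aryl ether, should remove all methyl and ethyl groups while the diaryl ethers, which offer no sp3 carbon, stay intact; aqueous methanol then releases the free phenols.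

**Compound list**

1 | 2-(benzyloxy)acetyl chloride | O=C(Cl)COCc1ccccc1 | starting material
2 | ethoxyacetylene (ethoxyethyne) | CCOC#C | starting material
3 | benzyloxyketene, 2-(benzyloxy)ethen-1-one (not isolated) | O=C=COCc1ccccc1 | intermediate
4 | 4-(benzyloxy)-3-ethoxycyclobut-2-en-1-one (racemic) | CCOC1=CC(=O)C1OCc2ccccc2 | intermediate
5 | 2,4,6-trimethoxyphenol | COc1cc(OC)c(O)c(OC)c1 | starting material
6 | trichloroethylene | ClC=C(Cl)Cl | starting material
7 | dichloroacetylene (not isolated) | ClC#CCl | intermediate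
8 | 2-{[(E)-1,2-dichloroethenyl]oxy}-1,3,5-trimethoxybenzene | COc1cc(OC)c(O/C(Cl)=C\Cl)c(OC)c1 | intermediate
9 | 2-[(chloroethynyl)oxy]-1,3,5-trimethoxybenzene (not isolated) | COc1cc(OC)c(OC#CCl)c(OC)c1 | intermediate
10 | lithium (2,4,6-trimethoxyphenoxy)acetylide (not isolated) | [Li]C#COc1c(OC)cc(OC)cc1OC | intermediate
11 | 2-(ethynyloxy)-1,3,5-trimethoxybenzene | C#COc1c(OC)cc(OC)cc1OC | intermediate
12 | (3Z)-4-(benzyloxy)-3-ethoxybuta-1,3-dien-1-one (not isolated) | O=C=C/C(OCC)=C/OCc1ccccc1 | intermediate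
13 | 4-[(Z)-2-(benzyloxy)-1-ethoxyethenyl]-3-(2,4,6-trimethoxyphenoxy)cyclobut-2-en-1-one (racemic, not isolated) | O=C1C=C(Oc2c(OC)cc(OC)cc2OC)C1/C(OCC)=C/OCc3ccccc3 | intermediate
14 | (3E,5Z)-6-(benzyloxy)-5-ethoxy-3-(2,4,6-trimethoxyphenoxy)hexa-1,3,5-trien-1-one (not isolated) | O=C=C/C(Oc1c(OC)cc(OC)cc1OC)=C\C(OCC)=C\OCc2ccccc2 | intermediate
15 | 6-(benzyloxy)-5-ethoxy-3-(2,4,6-trimethoxyphenoxy)cyclohexa-2,4-dien-1-one (racemic, not isolated) | O=C1C=C(Oc2c(OC)cc(OC)cc2OC)C=C(OCC)C1OCc3ccccc3 | intermediate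
16 | 2-(benzyloxy)-3-ethoxy-5-(2,4,6-trimethoxyphenoxy)phenol | CCOc1cc(Oc2c(OC)cc(OC)cc2OC)cc(O)c1OCc3ccccc3 | intermediate
17 | 2-(benzyloxy)-1,3-diethoxy-5-(2,4,6-trimethoxyphenoxy)benzene | CCOc1cc(Oc2c(OC)cc(OC)cc2OC)cc(OCC)c1OCc3ccccc3 | intermediate
18 | 2,6-diethoxy-4-(2,4,6-trimethoxyphenoxy)phenol | CCOc1cc(Oc2c(OC)cc(OC)cc2OC)cc(OCC)c1O | intermediate
19 | 5-bromo-1,2,3-trimethoxybenzene | COc1cc(Br)cc(OC)c1OC | starting material
20 | 1-bromo-2-[chloro(methoxy)methyl]-3,4,5-trimethoxybenzene (racemic, not isolated) | COC(Cl)c1c(Br)cc(OC)c(OC)c1OC | intermediate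
21 | 6-bromo-2,3,4-trimethoxybenzaldehyde | COc1cc(Br)c(C=O)c(OC)c1OC | intermediate
22 | 6-bromo-2,3,4-trimethoxyphenyl formate (not isolated) | COc1cc(Br)c(OC=O)c(OC)c1OC | intermediate
23 | 6-bromo-2,3,4-trimethoxyphenol | COc1cc(Br)c(O)c(OC)c1OC | intermediate
24 | 4-bromo-2,6-dimethoxyphenol | COc1cc(Br)cc(OC)c1O | starting material
25 | 2-(benzyloxy)-5-bromo-1,3-dimethoxybenzene | COc1cc(Br)cc(OC)c1OCc2ccccc2 | intermediate
26 | [4-(benzyloxy)-3,5-dimethoxyphenyl]lithium (not isolated) | [Li]c1cc(OC)c(OCc2ccccc2)c(OC)c1 | intermediate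
27 | lithium [4-(benzyloxy)-3,5-dimethoxyphenyl]tri(propan-2-yloxy)borate (not isolated) | [Li+].CC(C)O[B-](OC(C)C)(OC(C)C)c1cc(OC)c(OCc2ccccc2)c(OC)c1 | intermediate
28 | [4-(benzyloxy)-3,5-dimethoxyphenyl]boronic acid | COc1cc(B(O)O)cc(OC)c1OCc2ccccc2 | intermediate
29 | 2-(benzyloxy)-5-(6-bromo-2,3,4-trimethoxyphenoxy)-1,3-dimethoxybenzene | COc1cc(Br)c(Oc2cc(OC)c(OCc3ccccc3)c(OC)c2)c(OC)c1OC | intermediate
30 | (3,4,5-trimethoxyphenyl)boronic acid | COc1cc(B(O)O)cc(OC)c1OC | starting material
31 | 1-bromo-3,4,5-trimethoxy-2-(3,4,5-trimethoxyphenoxy)benzene | COc1cc(Br)c(Oc2cc(OC)c(OC)c(OC)c2)c(OC)c1OC | intermediate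
32 | 1-[2,6-diethoxy-4-(2,4,6-trimethoxyphenoxy)phenoxy]-2-[4-(benzyloxy)-3,5-dimethoxyphenoxy]-3,4,5-trimethoxybenzene (tetramer benzyl ether) | COc1cc(OC)c(Oc2cc(OCC)c(Oc3cc(OC)c(OC)c(OC)c3Oc3cc(OC)c(OCc4ccccc4)c(OC)c3)c(OCC)c2)c(OC)c1 | intermediate
33 | 4-{6-[2,6-diethoxy-4-(2,4,6-trimethoxyphenoxy)phenoxy]-2,3,4-trimethoxyphenoxy}-2,6-dimethoxyphenol (tetramer phenol) | COc1cc(OC)c(Oc2cc(OCC)c(Oc3cc(OC)c(OC)c(OC)c3Oc3cc(OC)c(O)c(OC)c3)c(OCC)c2)c(OC)c1 | intermediate
34 | 1-(4-{6-[2,6-diethoxy-4-(2,4,6-trimethoxyphenoxy)phenoxy]-2,3,4-trimethoxyphenoxy}-2,6-dimethoxyphenoxy)-2-[4-(benzyloxy)-3,5-dimethoxyphenoxy]-3,4,5-trimethoxybenzene (hexamer benzyl ether) | COc1cc(OC)c(Oc2cc(OCC)c(Oc3cc(OC)c(OC)c(OC)c3Oc3cc(OC)c(Oc4cc(OC)c(OC)c(OC)c4Oc4cc(OC)c(OCc5ccccc5)c(OC)c4)c(OC)c3)c(OCC)c2)c(OC)c1 | intermediate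
35 | 4-[6-(4-{6-[2,6-diethoxy-4-(2,4,6-trimethoxyphenoxy)phenoxy]-2,3,4-trimethoxyphenoxy}-2,6-dimethoxyphenoxy)-2,3,4-trimethoxyphenoxy]-2,6-dimethoxyphenol (hexamer phenol) | COc1cc(OC)c(Oc2cc(OCC)c(Oc3cc(OC)c(OC)c(OC)c3Oc3cc(OC)c(Oc4cc(OC)c(OC)c(OC)c4Oc4cc(OC)c(O)c(OC)c4)c(OC)c3)c(OCC)c2)c(OC)c1 | intermediate
36 | 1-{4-[6-(4-{6-[2,6-diethoxy-4-(2,4,6-trimethoxyphenoxy)phenoxy]-2,3,4-trimethoxyphenoxy}-2,6-dimethoxyphenoxy)-2,3,4-trimethoxyphenoxy]-2,6-dimethoxyphenoxy}-3,4,5-trimethoxy-2-(3,4,5-trimethoxyphenoxy)benzene (fully alkylated octamer) | COc1cc(OC)c(Oc2cc(OCC)c(Oc3cc(OC)c(OC)c(OC)c3Oc3cc(OC)c(Oc4cc(OC)c(OC)c(OC)c4Oc4cc(OC)c(Oc5cc(OC)c(OC)c(OC)c5Oc5cc(OC)c(OC)c(OC)c5)c(OC)c4)c(OC)c3)c(OCC)c2)c(OC)c1 | intermediate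
37 | CNP0206369.0: compound 36 with all nineteen methoxy and both ethoxy groups replaced by hydroxyl (achiral) | Oc1cc(O)c(Oc2cc(O)c(Oc3cc(O)c(O)c(O)c3Oc3cc(O)c(Oc4cc(O)c(O)c(O)c4Oc4cc(O)c(Oc5cc(O)c(O)c(O)c5Oc5cc(O)c(O)c(O)c5)c(O)c4)c(O)c3)c(O)c2)c(O)c1 | target

**Step count and risks**

Total step count: 18. Longest linear sequence: 11 steps (steps 2, 3, 4, 5, 6, 13, 14, 15, 16, 17, 18).

Steps most likely to fail:

1. Step 4. The vinylketene may be consumed by dimerisation or oligomerisation, or the aryl ynol ether may polymerise at the temperature needed to open the cyclobutenone, so that no cycloadduct forms. The fallback gives up the annulation for ring B and makes the A–O–B ether by Ullmann coupling; it sets out from 19 and 5 and comes back to the route at 17. Compound 19 is demethylated with BBr3 in CH2Cl2 to 5-bromobenzene-1,2,3-triol F1, which is triethylated (EtI, K2CO3, DMF, Ar) to 5-bromo-1,2,3-triethoxybenzene F2. AlCl3 in CH2Cl2 then removes only the central ethyl group, the out-of-plane and chelating middle alkoxy group of a 1,2,3-trialkoxybenzene, to give 4-bromo-2,6-diethoxyphenol F3. Benzylation (BnBr, K2CO3, DMF) gives 2-(benzyloxy)-5-bromo-1,3-diethoxybenzene F4, and coupling of this unhindered bromide with the hindered phenol 5 (CuI, picolinic acid, K3PO4, DMSO, 90 °C) should give 17.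

2. Step 13 (the same holds for steps 15 and 17). Carbon–oxygen bond formation may be too slow because both partners are electron-rich and ortho-oxygenated, so that hydrodebromination of the bromide and oxidation of the phenolate take over. The fallback uses a bromide activated by an ortho-formyl group and unveils the next oxygen afterwards; it sets out from 18 and 21 and comes back to the route at 32. Copper-catalysed coupling of 18 with 21 (CuI, picolinic acid, K3PO4, DMSO, 80 °C; the formyl group activates the C–Br bond towards oxidative addition and towards addition–elimination) gives 6-[2,6-diethoxy-4-(2,4,6-trimethoxyphenoxy)phenoxy]-2,3,4-trimethoxybenzaldehyde F5. mCPBA in CH2Cl2 converts it by Dakin-type oxidation into 6-[2,6-diethoxy-4-(2,4,6-trimethoxyphenoxy)phenoxy]-2,3,4-trimethoxyphenyl formate F6, and acid-catalysed methanolysis gives 6-[2,6-diethoxy-4-(2,4,6-trimethoxyphenoxy)phenoxy]-2,3,4-trimethoxyphenol F7. Chan–Lam arylation of F7 with 28 under the conditions of step 11 then gives 32. The same three operations starting from 33 or 35 would replace steps 15 and 17.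

3. Step 18. Cleavage of some of the twenty-one alkyl ethers may stay incomplete, and the pyrogallol-type rings may be oxidised by air during isolation of the free polyphenol. The fallback changes the isolation to capture and release; it sets out from 36 and comes back to the route at 37. After the BBr3 treatment and quench, the crude product is not purified as the free phenol but acetylated at once (Ac2O, pyridine, DMAP, Ar) to the henicosaacetate of the target F8. This is stable to air and chromatography on silica, so incompletely dealkylated material can be separated and returned to BBr3. Deacetylation of F8 with HCl in MeOH (from AcCl) under argon should then release 37 under non-oxidising conditions.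

**Further compounds**

F1 | step 4 | 5-bromobenzene-1,2,3-triol | Oc1cc(Br)cc(O)c1O
F2 | step 4 | 5-bromo-1,2,3-triethoxybenzene | CCOc1cc(Br)cc(OCC)c1OCC
F3 | step 4 | 4-bromo-2,6-diethoxyphenol | CCOc1cc(Br)cc(OCC)c1O
F4 | step 4 | 2-(benzyloxy)-5-bromo-1,3-diethoxybenzene | CCOc1cc(Br)cc(OCC)c1OCc2ccccc2
F5 | step 13 | 6-[2,6-diethoxy-4-(2,4,6-trimethoxyphenoxy)phenoxy]-2,3,4-trimethoxybenzaldehyde | CCOc1cc(Oc2c(OC)cc(OC)cc2OC)cc(OCC)c1Oc3cc(OC)c(OC)c(OC)c3C=O
F6 | step 13 | 6-[2,6-diethoxy-4-(2,4,6-trimethoxyphenoxy)phenoxy]-2,3,4-trimethoxyphenyl formate | CCOc1cc(Oc2c(OC)cc(OC)cc2OC)cc(OCC)c1Oc3cc(OC)c(OC)c(OC)c3OC=O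
F7 | step 13 | 6-[2,6-diethoxy-4-(2,4,6-trimethoxyphenoxy)phenoxy]-2,3,4-trimethoxyphenol | CCOc1cc(Oc2c(OC)cc(OC)cc2OC)cc(OCC)c1Oc3cc(OC)c(OC)c(OC)c3O
F8 | step 18 | henicosaacetate of the target (every hydroxyl of 37 as acetate) | CC(=O)Oc1cc(OC(C)=O)c(Oc2cc(OC(C)=O)c(Oc3cc(OC(C)=O)c(OC(C)=O)c(OC(C)=O)c3Oc3cc(OC(C)=O)c(Oc4cc(OC(C)=O)c(OC(C)=O)c(OC(C)=O)c4Oc4cc(OC(C)=O)c(Oc5cc(OC(C)=O)c(OC(C)=O)c(OC(C)=O)c5Oc5cc(OC(C)=O)c(OC(C)=O)c(OC(C)=O)c5)c(OC(C)=O)c4)c(OC(C)=O)c3)c(OC(C)=O)c2)c(OC(C)=O)c1
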